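Assumption: the SMILES is read as (5S,6R,8R,9R,10S,13S), that is the normal labdane series with 5α-H, 6β-OAc, 8α-Me/8β-H, 9α-O, 10β-Me. Labdane numbering is used throughout.

## Retrosynthetic overview
1. The target 13 comes from the Δ7 6β-alcohol 11 by OH-directed hydrogenation (sets C8) and acetylation.
2. 11 comes from butenolide diol 10 by the key C13–O bond. A catalyst-controlled 5-exo oxa-Michael addition of the 9α tertiary alcohol closes the tetrahydrofuran ring and sets C13.
3. 10 comes from iodide 8 and 4-bromofuran-2(5H)-one 9 by reductive C12–C13 coupling. The lactone ring is brought in intact.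
4. 8 comes from Δ7 ester 3 by ring B oxidation: C6 allylic oxidation, C9 γ-hydroxylation, then hydride reduction (sets C9 and C6).
5. 3 comes from (+)-sclareolide 1, which supplies rings A and B, C5, C10 and the C9–C11 bond. Ring order: decalin from the pool, then the lactone, then the tetrahydrofuran last.

## Route

Step 1
Reactants: 1 (+)-sclareolide
Product: 3 methyl 13,14,15,16-tetranorlabd-7-en-12-oate, via 8α-hydroxy ester 2 (not isolated)
Conditions: MeOH, conc. H2SO4 (cat.), reflux, 24 h; chromatography on AgNO3-impregnated SiO2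
Reagents that add atoms: methanol, CO
Why: Acid-catalysed lactone methanolysis, then E1 dehydration of the tertiary 8α-alcohol with loss of the axial 7α-H, gives mainly the trisubstituted Δ7 alkene; the minor Δ8(9) and Δ8(17) isomers are removed, and C5, C9 and C10 come unchanged from 1.

Step 2
Reactants: 3 methyl 13,14,15,16-tetranorlabd-7-en-12-oate
Product: 4 methyl 6-oxo-13,14,15,16-tetranorlabd-7-en-12-oate
Conditions: CrO3, 3,5-dimethylpyrazole, CH2Cl2, −20 °C
Reagents that add atoms: chromium trioxide, O=[Cr](=O)=O
Why: The CrO3–dimethylpyrazole allylic oxidation attacks the only allylic CH2 (C6) of the Δ7 alkene and gives the 7-en-6-one, as is usual for drim-7-enes; the 5α-H stays in the more stable trans-decalin form.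

Step 3
Reactants: 4 methyl 6-oxo-13,14,15,16-tetranorlabd-7-en-12-oate
Product: 6 methyl 9α-hydroxy-6-oxo-13,14,15,16-tetranorlabd-7-en-12-oate, via 9α-hydroperoxide 5 (not isolated)
Conditions: Cu(OTf)2 (10 mol %), 1,1,3,3-tetramethylguanidine, O2 (1 atm), THF, 0 °C to rt; then P(OEt)3
Reagents that add atoms: dioxygen, O=O
Why: In this copper-catalysed vinylogous aerobic oxidation, base and divalent copper form the extended 6,8-dienolate by removing the γ-H at C9, O2 adds at the tertiary γ-carbon from the α face (axial, anti to the 10β-methyl), and the phosphite reduces the hydroperoxide, which sets the 9α-OH.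

Step 4
Reactants: 6 methyl 9α-hydroxy-6-oxo-13,14,15,16-tetranorlabd-7-en-12-oate
Product: 7 13,14,15,16-tetranorlabd-7-ene-6β,9α,12-triol
Conditions: LiAlH4, THF, −20 to 0 °C; then H2O, aq NaOH
Reagents that add atoms: none
Why: In this hydride reduction the ester goes to the primary alcohol and the enone is reduced 1,2 from the open α face, because the 4β- and 10β-methyls block the β face, which sets the axial 6β-OH (6R).

Step 5
Reactants: 7 13,14,15,16-tetranorlabd-7-ene-6β,9α,12-triol
Product: 8 12-iodo-13,14,15,16-tetranorlabd-7-ene-6β,9α-diol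
Conditions: I2, PPh3, imidazole, CH2Cl2, 0 °C
Reagents that add atoms: iodine, II
Why: The Garegg–Samuelsson (Appel-type) iodination takes the unhindered primary alcohol in preference to the hindered axial allylic 6β-OH and the tertiary 9α-OH, and no stereocenter is touched.

Step 6
Reactants: 8 12-iodo-13,14,15,16-tetranorlabd-7-ene-6β,9α-diol; 9 4-bromofuran-2(5H)-one
Product: 10 6β,9α-dihydroxylabda-7,13-dien-16,15-olide
Conditions: NiBr2(dme) (10 mol %), 4,4'-di-tert-butyl-2,2'-bipyridine (10 mol %), Zn dust, DMA, 25 °C
Reagents that add atoms: none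
Why: Nickel-catalysed reductive cross-electrophile coupling of a primary alkyl iodide with a vinyl bromide forms C12–C13 without a preformed organometallic, so both free hydroxyls survive; direct radical addition to C13 followed by bromide loss leads to the same product, and no stereocenter is formed.

Step 7
Reactants: 10 6β,9α-dihydroxylabda-7,13-dien-16,15-olide
Product: 11 (13S)-9α,13-epoxy-6β-hydroxylabd-7-en-16,15-olide
Conditions: bifunctional iminophosphorane (BIMP) catalyst [tert-leucine-derived 3,5-(CF3)2C6H3-thiourea carrying a (4-MeOC6H4)3P=N– group] (10 mol %), toluene, 0 °C, 48 h; filtration through SiO2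
Reagents that add atoms: none
Why: Proposed new method: a catalyst-controlled 5-exo-trig oxa-Michael spirocyclisation of a tertiary alcohol onto a β,β-disubstituted butenolide. The iminophosphorane superbase site takes the 9α-O–H proton while the thiourea N–H pair binds the lactone carbonyl, so O–H removal, C13–O bond formation and enolate stabilisation happen within one organised ion pair, and the iminophosphonium then protonates the enolate at C14. Full substitution at C9 (gem-dialkyl effect) and the three-atom tether make closure fast and roughly thermoneutral to downhill. The chiral pocket (both catalyst antipodes are accessible and the matched one is kept) exposes the Si face of C13 to give 13S, and any 13-epimer is returned to 10 by retro-addition under the same catalyst and recycled. The closest known reaction type is the BIMP-catalysed enantioselective intramolecular oxa-Michael addition of primary and secondary alcohols to β-monosubstituted enoates, which has not been shown for tertiary alcohols, butenolides or tetrasubstituted spiro centres.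

Step 8
Reactants: 11 (13S)-9α,13-epoxy-6β-hydroxylabd-7-en-16,15-olide
Product: 12 (13S)-9α,13-epoxy-6β-hydroxy-8βH-labdan-16,15-olide
Conditions: [Ir(cod)(PCy3)(py)]PF6 (5 mol %), H2 (1–10 bar), CH2Cl2, rt
Reagents that add atoms: none
Why: In this hydroxyl-directed homogeneous hydrogenation the cationic iridium catalyst binds the 6β-OH (the only free OH now that O9 is an ether) and delivers H2 to the β face of the trisubstituted alkene, as with 3-methylcyclohex-2-enols, which gives 8β-H and the equatorial 8α-methyl (8R).

Step 9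
Reactants: 12 (13S)-9α,13-epoxy-6β-hydroxy-8βH-labdan-16,15-olide
Product: 13 target
Conditions: Ac2O, DMAP, pyridine, 40 °C
Reagents that add atoms: acetic anhydride, CC(=O)OC(C)=O
Why: DMAP-catalysed acyl transfer acetylates the hindered axial 6β-OH with retention, and the mild base leaves the β-alkoxy lactone and all six stereocenters intact.

## Compound list
1 | (+)-sclareolide (13,14,15,16-tetranorlabdan-8α,12-olide; 5α-H, 9α-H, 8β-Me, 10β-Me) | C1C[C@@](C)(OC(=O)C3)[C@H]3[C@@]2(C)CCCC(C)(C)[C@H]12 | starting material
2 | methyl 8α-hydroxy-13,14,15,16-tetranorlabdan-12-oate (not isolated) | C1C[C@@](C)(O)[C@H](CC(=O)OC)[C@@]2(C)CCCC(C)(C)[C@H]12 | intermediate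
3 | methyl 13,14,15,16-tetranorlabd-7-en-12-oate (5α-H, 9α-H, 10β-Me) | C1C=C(C)[C@H](CC(=O)OC)[C@@]2(C)CCCC(C)(C)[C@H]12 | intermediate
4 | methyl 6-oxo-13,14,15,16-tetranorlabd-7-en-12-oate | O=C1C=C(C)[C@H](CC(=O)OC)[C@@]2(C)CCCC(C)(C)[C@H]12 | intermediate
5 | methyl 9α-hydroperoxy-6-oxo-13,14,15,16-tetranorlabd-7-en-12-oate (not isolated) | O=C1C=C(C)[C@](OO)(CC(=O)OC)[C@@]2(C)CCCC(C)(C)[C@H]12 | intermediate
6 | methyl 9α-hydroxy-6-oxo-13,14,15,16-tetranorlabd-7-en-12-oate | O=C1C=C(C)[C@](O)(CC(=O)OC)[C@@]2(C)CCCC(C)(C)[C@H]12 | intermediate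
7 | 13,14,15,16-tetranorlabd-7-ene-6β,9α,12-triol | O[C@@H]1C=C(C)[C@](O)(CCO)[C@@]2(C)CCCC(C)(C)[C@H]12 | intermediate
8 | 12-iodo-13,14,15,16-tetranorlabd-7-ene-6β,9α-diol | O[C@@H]1C=C(C)[C@](O)(CCI)[C@@]2(C)CCCC(C)(C)[C@H]12 | intermediate
9 | 4-bromofuran-2(5H)-one | O=C1C=C(Br)CO1 | starting material
10 | 6β,9α-dihydroxylabda-7,13-dien-16,15-olide | O[C@@H]1C=C(C)[C@](O)(CCC3=CC(=O)OC3)[C@@]2(C)CCCC(C)(C)[C@H]12 | intermediate
11 | (13S)-9α,13-epoxy-6β-hydroxylabd-7-en-16,15-olide | O[C@@H]1C=C(C)[C@]2(CC[C@]3(COC(=O)C3)O2)[C@@]2(C)CCCC(C)(C)[C@H]12 | intermediate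
12 | (13S)-9α,13-epoxy-6β-hydroxy-8βH-labdan-16,15-olide | O[C@@H]1C[C@@H](C)[C@]2(CC[C@]3(COC(=O)C3)O2)[C@@]2(C)CCCC(C)(C)[C@H]12 | intermediate
13 | (5S,6R,8R,9R,10S,13S)-6-acetoxy-9,13-epoxylabdan-16,15-olide | CC(=O)O[C@@H]1C[C@@H](C)[C@]2(CC[C@]3(COC(=O)C3)O2)[C@@]2(C)CCCC(C)(C)[C@H]12 | target

## Step count and risks
Total step count: 9. Longest linear sequence: 9 (from 1).

Steps most likely to fail:

Step 7 (the new spirocyclisation). The tertiary alcohol may be too weak a pronucleophile, the equilibrium may favour the open butenolide, or face control at C13 may be poor. The fallback uses known chemistry, sets out from iodide 8 and comes back at 11.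
- The same nickel reductive coupling, run with methyl 3-bromobut-3-enoate in place of 9, gives methyl 6β,9α-dihydroxylabda-7,13(16)-dien-15-oate F1.
- I2 and NaHCO3 in MeCN at 0 °C bring about an irreversible Markovnikov 5-exo iodoetherification of the 1,1-disubstituted alkene, while the hindered Δ7 alkene is left alone.
- This gives methyl (13S)-9α,13-epoxy-6β-hydroxy-16-iodolabd-7-en-15-oate F2 together with its C13 epimer, and the two are separated on silica.
- LiOH hydrolysis gives (13S)-9α,13-epoxy-6β-hydroxy-16-iodolabd-7-en-15-oic acid F3.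
- Warming F3 with Cs2CO3 in DMF closes the γ-lactone by carboxylate displacement of the iodide, which gives 11.

Step 3 (γ-hydroxylation). Deprotonation may occur at the C17 methyl or at C5, and the β-hydroxy ester product may eliminate or undergo retro-aldol cleavage in base. The fallback sets out from enone 4 and comes back at 6.
- TBSOTf and Et3N in CH2Cl2 give the isolated methyl 6-(tert-butyldimethylsilyloxy)-13,14,15,16-tetranorlabda-6,8-dien-12-oate F4.
- Buffered mCPBA at −20 °C (vinylogous Rubottom oxidation) epoxidises the C8=C9 bond from the α face.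
- Collapse of the epoxide and loss of the silyl group on mild acidic work-up give 6 without any base or O2.

Step 8 (directed hydrogenation). The 6β-OH sits between two axial methyls and may bind iridium poorly, in which case α-face addition would give the 8-epimer. The fallback sets out from 11 and comes back at the target 13.
- Acetylation first (Ac2O, DMAP, pyridine) gives (13S)-6β-acetoxy-9α,13-epoxylabd-7-en-16,15-olide F5.
- Radical hydrogen-atom-transfer hydrogenation follows, with Mn(dpm)3 (10 mol %), PhSiH3 and t-BuOOH in i-PrOH at rt.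
- This proceeds through the tertiary C8 radical and gives the thermodynamically preferred equatorial 8α-methyl, because the 8β-methyl isomer would suffer 1,3-diaxial strain with the 10β-methyl and the 6β-acetate.

## Further compounds
F1 | step 7 | methyl 6β,9α-dihydroxylabda-7,13(16)-dien-15-oate | O[C@@H]1C=C(C)[C@](O)(CCC(=C)CC(=O)OC)[C@@]2(C)CCCC(C)(C)[C@H]12
F2 | step 7 | methyl (13S)-9α,13-epoxy-6β-hydroxy-16-iodolabd-7-en-15-oate | O[C@@H]1C=C(C)[C@]2(CC[C@@](CI)(CC(=O)OC)O2)[C@@]2(C)CCCC(C)(C)[C@H]12
F3 | step 7 | (13S)-9α,13-epoxy-6β-hydroxy-16-iodolabd-7-en-15-oic acid | O[C@@H]1C=C(C)[C@]2(CC[C@@](CI)(CC(=O)O)O2)[C@@]2(C)CCCC(C)(C)[C@H]12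
F4 | step 3 | methyl 6-(tert-butyldimethylsilyloxy)-13,14,15,16-tetranorlabda-6,8-dien-12-oate | CC(C)(C)[Si](C)(C)OC1=CC(C)=C(CC(=O)OC)[C@@]2(C)CCCC(C)(C)[C@H]12
F5 | step 8 | (13S)-6β-acetoxy-9α,13-epoxylabd-7-en-16,15-olide | CC(=O)O[C@@H]1C=C(C)[C@]2(CC[C@]3(COC(=O)C3)O2)[C@@]2(C)CCCC(C)(C)[C@H]12
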